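(The data come from a simulation from invented constants; scatter was added.)

The larch run built up intermediate at a net fractional rate of 0.0880 h⁻¹ over its first 1.33 h, as read from one scattered reading. Birch gave 0.0827 h⁻¹ and elm, with half the reagent, gave 0.0421 h⁻¹. We read this early rate as a pseudo-first-order constant for starting material, at the reagent charge of each run.

| flask | starting material | reagent | protic impurity | remark | time |
|---|---|---|---|---|---|
| larch | 0.034 M | 0.040 M | 2.5 mM | run made earlier |  |
| birch | 0.075 M | 0.040 M | 2.5 mM | run made earlier |  |
| elm | 0.050 M | 0.020 M | 2.5 mM | run made earlier |  |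
| flask | 0.050 M | 0.0400 M | 2.50 mM |  | 25 h |

| run | time / h | intermediate / % | target / % |
|---|---|---|---|
| larch | 1.33 | 11.7 | 1.3 |
| larch | 2.50 | 15.1 | 0.4 |
| larch | 5.00 | 22.3 | 3.1 |
| larch | 10.0 | 21.5 | 5.1 |
| larch | 15.0 | 17.4 | 5.2 |
| larch | 30.0 | 8.2 | 8.9 |
| birch | 1.33 | 11.0 | 0 |
| birch | 2.50 | 14.6 | 2.9 |
| birch | 5.00 | 20.2 | 1.0 |
| birch | 10.0 | 14.8 | 2.0 |
| birch | 15.0 | 9.4 | 3.9 |
| birch | 30.0 | 0.3 | 5.1 |
| elm | 1.33 | 5.6 | 1.8 |
| elm | 3.00 | 10.4 | 0 |
| elm | 6.00 | 10.9 | 0 |
| elm | 15.0 | 7.4 | 1.9 |
| elm | 30.0 | 3.0 | 4.7 |

(scatter of a reading: 1 percentage point)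

- the analysis behind the earlier runs scatters by 1 percentage point, standard deviation

* the moment within 25 h at which there is most intermediate
* the amount of intermediate, in percent of the starting material charged, at that time

At a peak, making has fallen to the rate of loss. Our bench rule skips that drift: we divide each run's top reading by its early rate. Larch gives 2.53 h, birch 2.44 h and elm 2.59 h, each carrying the scatter of 1 percentage point per reading. Their mean, 2.52 h, we call the hold-up time.

The flask has the reagent of larch and birch, so we take their mean early rate, 0.0853 h⁻¹, and expect a peak of 21.5%. The rule assumes that the peak keeps one proportion to the early rate. The runs test this from 0.400 to 1.18 equivalents of reagent to starting material. The flask, at 0.800, lies inside that span. Beyond it, the rule is unread.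

The forecast gave 22% at 6 h, and said of itself: “This is an interpolation, not a fitted model.”

The flask gives 21.6% at 5.93 h.

    starting material + reagent → intermediate + by-product (k = 2.80 M⁻¹ h⁻¹)
    intermediate → target (k = 0.0330 h⁻¹)
    target ⇌ isomer of the product (K = 0.880, k = 0.360 h⁻¹)
    starting material + protic impurity → quenched substrate (k = 12.0 M⁻¹ h⁻¹)
    intermediate → side product (k = 0.130 h⁻¹)

At 4.80 h the flask made intermediate 1.21 times as fast as it used it, and at its peak 58.4% of the starting material remained. By 25.0 h that ratio stood at 0.564, with side product at 46.6% and target at 6.45%. The flask's own hold-up, its peak over our early rate, is 2.53 h. The same flask with 0.10 M of reagent has 2.00 equiv, above the tested span. Hold-up times the early rate scaled by reagent gives 53.8% there. The computed peak is 40.2%, lower than the rule gave.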